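Friday's small charge of Jb, 0.0550 M against 0.15 M of Ja, may stop that flask early. Monday's feeds its Ja over 2.0 min and starts with less Jc than Friday's.

| setting | amber | red | Monday's | Friday's |
|---|---|---|---|---|
| Ja | 0.11 M (fed, over 2.0 min) | 0.11 M (fed, over 2.0 min) | 0.11 M (fed, over 2.0 min) | 0.15 M |
| Jb | 0.083 M | 0.11 M | 0.0550 M | 0.0550 M |
| Jc | 0.26 mM | 0.26 mM | 0.26 mM | 1.0 mM |
| remark | run made earlier; the fed solution adds 0.50 times the starting volume | run made earlier; the fed solution adds 0.50 times the starting volume | the fed solution adds 0.50 times the starting volume | everything together at the start, the whole solution of Ja included, so that from the start the volume is larger by 0.50 times the starting volume |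
| time |  |  | 2.0 min | 2.0 min |

| run | time / s | Jd / % |
|---|---|---|
| amber | 12.0 | 1.0 |
| amber | 25.0 | 3.3 |
| amber | 40.0 | 7.6 |
| amber | 50.0 | 11.0 |
| amber | 60.0 | 14.5 |
| amber | 80.0 | 21.7 |
| red | 10.0 | 0.6 |
| red | 15.0 | 1.6 |
| red | 25.0 | 3.5 |
| red | 40.0 | 7.6 |
| red | 60.0 | 14.9 |
| red | 80.0 | 22.5 |

(each reading ± 0.3 percentage points)

- charges are per starting volume, the dose included; the dosed solution carries all of it
- percentages count the whole charge, also what has not yet gone in
- no earlier run changes the charge of Jc; that part of a forecast is a guess

1. which one finishes higher in amount of Jd, in percent of the Ja charged ("neither" within 2 percentage points) (Monday's / Friday's / neither)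
2. amount of Jd at the end, in percent of the Ja charged, Monday's
3. amount of Jd at the end, in percent of the Ja charged, Friday's

The first way to Friday's number is a count. Take one Jb per Jd, which is an assumption the runs do not prove. The ceiling, the Jb charged over the Ja charged (Jb being the limiting reagent), then gives

  Friday's: 36.7%
  Monday's: 50.0%

The second way is a rate. In red, Ja enters steadily, so its share in the flask grows as time over dosing time. If that share reacts at first order with constant k, integrating gives, early on,

  Jd = k × time × time / (2 × dosing time)

The reading at 40.0 s gives

  k = 0.0114 s⁻¹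

Scaling by Friday's catalyst, thinned by the larger volume and taken as first order (a guess), gives

  0.0292 s⁻¹

Integrating for Friday's batch gives

  Jd = 97.0% at 2.0 min

The two ways part. That much Jd in Friday's needs 0.146 M of Jb, more than the 0.0550 M charged. The rate way cheats, since it holds Jb level while asking for more than the charge, so Friday's reckoning stays at the ceiling.

For Monday's, extending the last slopes to 2.0 min reads 37.7% for red and 36.1% for amber. Carrying that trend in Jb down to Monday's charge gives my own 34.4%, below its ceiling. On this reckoning Friday's leads by 2.3 percentage points, more than the margin.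

The forecast says Friday's, with 33% for Monday's, lower than my figure, and 36% for Friday's, lower than my ceiling: “Jb should be used up within about a minute”.

The flasks give 31.2% for Monday's and 36.6% for Friday's, so Friday's finishes higher, and Friday's stands at its ceiling.

    Ja + Jc → Je (k = 78.9 L mol⁻¹ s⁻¹)
    Jb + Je → Jf (k = 148 L mol⁻¹ s⁻¹)
    Jf → Jg (k = 10.9 s⁻¹)
    Jg → Jc + Jd (k = 81.9 s⁻¹)
    Jf → Jh (k = 0.00948 s⁻¹)

Friday's has come to rest: Jb stands at 0% after 2.00 min, and Jd reads 36.6% after 20.0 min. Monday's has not come to rest: at 2.00 min it holds 38% of its Jb. After 20.0 min its Jb stands at 0% and its Jd has climbed to its ceiling, 50.0%.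

(Readings and results stem from a simulated flask for substances that don't exist, noise included.)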